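The summer run, at 0.60 equiv of reagent, had made 50.8% product by 10.0 min, and the new flask repeated its charges with half the free catalyst, so I began with what that run could say about reagent.

- summer: substrate 0.10 M; reagent 0.60 equiv; free catalyst 0.14 mol%; run made earlier
- flask: substrate 0.10 M; reagent 0.600 equiv; free catalyst 0.069 mol%

summer run (percent of the substrate charged)

| time / min | product / % |
|---|---|
| 0.833 | 13.7 |
| 2.50 | 26.8 |
| 5.00 | 39.4 |
| 8.00 | 46.6 |
| 10.0 | 50.8 |

(standard deviation of a reading: 0.5 percentage points)

- the numbers in the tables scatter with a standard deviation of 0.5 percentage points
- no earlier run changes the charge of free catalyst; that part of a forecast is a guess
- no earlier run changes the charge of reagent; that part of a forecast is a guess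

- apparent order in reagent when 30% of the substrate are converted (percent change of the rate of making product for one percent more reagent charged)

Where did the flask stop? Assuming one reagent per product, reagent was the limiting reagent and I expected the flask to end near 60.0% product, so at 30% it held 50.0% of its charge.

What, then, did one percent more reagent charged do there? It added the same amount to a smaller remainder, and I reckoned 2.00 for the leverage L, the reagent charged divided by the reagent left at that conversion; with the conversion held fixed, so that substrate and product stay the same, the apparent order is L times the order in reagent left.

Did less catalyst alter this? L holds no catalyst, and a constant factor on the rate drops out of a percent change, so, guessing first order in reagent left, I committed to 2.00. The forecast gave 1.8, between 1 and 2.3, lower than my figure on the ground that “Partial saturation would lower the value”.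

The flask gave 1.7, inside that range.

    reagent + free catalyst → catalyst intermediate A (k = 77.0 M⁻¹ s⁻¹)
    catalyst intermediate A ⇌ by-product + catalyst intermediate B (K = 0.280 M, k = 130 s⁻¹)
    substrate + catalyst intermediate B → catalyst intermediate C (k = 140 M⁻¹ s⁻¹)
    catalyst intermediate C → free catalyst + product (k = 13.0 s⁻¹)
    free catalyst + by-product ⇌ idle complex, settled at all times (K = 68.0 M⁻¹)

Dividing by L left 0.870 as this flask's order in reagent left, and part of the apparent order came from the idle complex, since the same flask without the association of free catalyst and by-product gave 1.4. For the run with twice the reagent of this flask, L fell to 1.33, and a rate equal to a constant times reagent left makes the time to that conversion go as ln L, a factor of 0.411; that run took 0.530 of this flask's time.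

The numbers in the tables come from a simulation for substances that don't exist, and the scatter is random.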